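The carbocycle of the tetrahydrochromone half (C4a, C5–C8, C8a; chromone numbering) is read as a dearomatised chromone benzo ring, and the cis pair O7/O8 is the feature exploited: both oxygens are traced to one O2 molecule added across the C7–C8 edge. In one operation an arene dioxygenase turns flat, commercial 2-methylchromone into the (7S,8S)-cis-7,8-dihydrodiol, forming both C–O bonds and both stereocentres and leaving a C5=C6 alkene. That alkene carries the trans-5,6-diol (anti epoxidation, hydrolysis at C5); the 2-methyl group is then benzylated and O8 is arylated with a paeonol-derived chromonyl boron reagent.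

Key step: step 1

Remark on the chemistry: chromone locants are used for the carbocycle of every intermediate; the dioxygenase is assumed to act in the facial sense it shows with naphthalene and bromobenzene, and paeonol is assumed to brominate para to its hydroxyl group.

Step 1
Reactants: 1 2-methylchromone
Product: 2 (7S,8S)-7,8-dihydroxy-2-methyl-7,8-dihydro-4H-chromen-4-one
Conditions: resting recombinant E. coli cells expressing toluene dioxygenase (todC1C2BA; naphthalene dioxygenase and engineered variants screened in parallel), glucose as electron source, phosphate buffer pH 7.2, air, 30 °C; EtOAc extraction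
Reagents that add atoms: dioxygen, O=O
Why: Proposed new method: a Rieske non-haem iron arene dioxygenase, supplied with two electrons from NADH through its reductase and ferredoxin, binds O2 side-on at the mononuclear iron (divalent in the resting state), and the iron-bound peroxide passes both oxygen atoms to one face of the C7–C8 edge, so that C7–O and C8–O form cis and the benzo ring loses its aromaticity. The closest known reaction type is the cis-dihydroxylation of naphthalene, quinolines, benzofuran and monosubstituted benzenes by toluene and naphthalene dioxygenases, whereas a chromone has not been shown as substrate. No ring is closed. Both new stereocentres, C7 and C8, are set by the chiral active site alone, and the usual facial sense of these enzymes (the one that gives the (1R,2S)-diol from naphthalene and the (1S,2S)-diol from bromobenzene) translates into (7S,8S) when the pyranone takes the place of the unoxidised ring. The step needs attack at the C7–C8 edge and not at C5–C6, plus no onward oxidation: the substrate helps because its methyl group offers no second arene, O1 makes C8 electron-rich while the peri C4 carbonyl deactivates and crowds C5, and a host without dihydrodiol dehydrogenase cannot rearomatise the diol to the catechol. Edge and facial selectivity still rest on the binding pocket, so a panel of wild-type and engineered dioxygenases would be screened and the regiochemistry and enantiopurity of 2 established before scale-up.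

Step 2
Reactants: 2 (7S,8S)-7,8-dihydroxy-2-methyl-7,8-dihydro-4H-chromen-4-one
Product: 3 (7S,8S)-7,8-(isopropylidenedioxy)-2-methyl-7,8-dihydro-4H-chromen-4-one
Conditions: 2,2-dimethoxypropane, TsOH·H2O (cat.), acetone, 0 °C; Et3N quench
Reagents that add atoms: 2,2-dimethoxypropane, COC(C)(C)OC
Why: Acid-catalysed transketalisation of the cis-vicinal diol is fast at 0 °C and should outrun acid-induced dehydration to the phenol, giving the cis-fused dioxolane without touching the C7–O or C8–O bond.

Step 3
Reactants: 3 (7S,8S)-7,8-(isopropylidenedioxy)-2-methyl-7,8-dihydro-4H-chromen-4-one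
Product: 5 (5S,6R,7S,8S)-5,6-dihydroxy-7,8-(isopropylidenedioxy)-2-methyl-5,6,7,8-tetrahydro-4H-chromen-4-one, via anti 5,6-epoxide 4 (not isolated)
Conditions: DMDO, acetone, 0 °C; then H2O, HClO4 (cat.), 0 °C
Reagents that add atoms: dimethyldioxirane, CC1(C)OO1; water, O
Why: Prilezhaev-type oxygen transfer from the dioxirane should occur at the only electron-rich alkene (C5=C6) on the face opposite the dioxolane, which sets C6, and acid-catalysed epoxide hydrolysis then breaks the C5–O bond, whose developing cation is stabilised by O1 through C4a=C8a, with backside entry of water, which sets C5 trans to O6 as in the opening of vinyl epoxides derived from other arene cis-diol acetonides.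

Step 4
Reactants: 5 (5S,6R,7S,8S)-5,6-dihydroxy-7,8-(isopropylidenedioxy)-2-methyl-5,6,7,8-tetrahydro-4H-chromen-4-one
Product: 6 5,6-bis-O-(tert-butyldimethylsilyl) ether of 5
Conditions: TBSOTf, 2,6-lutidine, CH2Cl2, 0 °C → rt
Reagents that add atoms: tert-butyldimethylsilyl triflate, CC(C)(C)[Si](C)(C)OS(=O)(=O)C(F)(F)F
Why: Silyl triflate silylation with a hindered pyridine base is strong enough for two crowded secondary alcohols and leaves the ketal, the pyranone and all four stereocentres alone.

Step 5
Reactants: 6 5,6-bis-O-(tert-butyldimethylsilyl) ether of 5; 7 benzyl bromide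
Product: 8 5,6-bis-O-(tert-butyldimethylsilyl)-7,8-O-isopropylidene-2-(2-phenylethyl) tetrahydrochromone
Conditions: LiN(i-Pr)2, THF, −78 °C; then 7, −78 → −40 °C
Reagents that add atoms: none
Why: Kinetic lateral lithiation of the 2-methyl group gives the vinylogous enolate of the 4-pyranone, which is C-alkylated by benzyl bromide in an SN2 reaction, while the only other γ-hydrogen sits on the oxygenated methine C8 and is kinetically far less accessible, so the ring stereocentres should stay intact.

Step 6
Reactants: 8 5,6-bis-O-(tert-butyldimethylsilyl)-7,8-O-isopropylidene-2-(2-phenylethyl) tetrahydrochromone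
Product: 9 5,6-bis-O-(tert-butyldimethylsilyl)-7,8-dihydroxy-2-(2-phenylethyl)-5,6,7,8-tetrahydro-4H-chromen-4-one
Conditions: AcOH/H2O/THF (3:1:1), 45 °C
Reagents that add atoms: none
Why: Acid-catalysed ketal hydrolysis in aqueous acetic acid is much faster than cleavage of hindered secondary TBS ethers, so the 7,8-diol should be released with O5 and O6 still protected and no stereocentre touched.

Step 7
Reactants: 10 paeonol
Product: 11 1-(5-bromo-2-hydroxy-4-methoxyphenyl)ethanone
Conditions: NBS, MeCN, 0 °C → rt
Reagents that add atoms: N-bromosuccinimide, O=C1CCC(=O)N1Br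
Why: Electrophilic aromatic bromination should go to C5, which is para to the hydroxyl and ortho to the methoxy group and less crowded than the position between the two donors.

Step 8
Reactants: 11 1-(5-bromo-2-hydroxy-4-methoxyphenyl)ethanone; 12 3-phenylpropanoyl chloride
Product: 13 2-acetyl-4-bromo-5-methoxyphenyl 3-phenylpropanoate
Conditions: Et3N, DMAP (cat.), CH2Cl2, 0 °C → rt
Reagents that add atoms: none
Why: DMAP-catalysed O-acylation of the phenol by the acid chloride (nucleophilic acyl substitution) places the acyl group next to the acetyl group for the intramolecular Claisen step.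

Step 9
Reactants: 13 2-acetyl-4-bromo-5-methoxyphenyl 3-phenylpropanoate
Product: 15 6-bromo-7-methoxy-2-(2-phenylethyl)-4H-chromen-4-one, via 1,3-diketone 14 (not isolated)
Conditions: LiN(SiMe3)2, THF, −78 °C → rt; then AcOH, conc. HCl, 90 °C
Reagents that add atoms: none
Why: Baker–Venkataraman rearrangement (the acetyl enolate attacks the neighbouring aryl ester) gives the 1,3-diketone, and acid-catalysed cyclodehydration of its phenol onto the distal carbonyl closes the 4-pyranone ring.

Step 10
Reactants: 15 6-bromo-7-methoxy-2-(2-phenylethyl)-4H-chromen-4-one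
Product: 17 potassium trifluoro[7-methoxy-4-oxo-2-(2-phenylethyl)-4H-chromen-6-yl]borate, via pinacol boronate 16 (not isolated)
Conditions: B2pin2, Pd(dppf)Cl2 (cat.), KOAc, 1,4-dioxane, 90 °C; then KHF2, MeOH/H2O, rt
Reagents that add atoms: bis(pinacolato)diboron, CC1(C)OB(OC1(C)C)B1OC(C)(C)C(C)(C)O1; potassium hydrogen difluoride, F.[F-].[K+]
Why: Miyaura borylation (oxidative addition of the aryl bromide to zerovalent palladium, acetate-assisted transmetalation with the diboron) followed by fluoride exchange gives a crystalline trifluoroborate that is free of pinacol and stable to storage.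

Step 11
Reactants: 9 5,6-bis-O-(tert-butyldimethylsilyl)-7,8-dihydroxy-2-(2-phenylethyl)-5,6,7,8-tetrahydro-4H-chromen-4-one; 17 potassium trifluoro[7-methoxy-4-oxo-2-(2-phenylethyl)-4H-chromen-6-yl]borate
Product: 18 5,6-bis-O-(tert-butyldimethylsilyl) ether of the target
Conditions: Cu(OAc)2·H2O (cat.), DMAP, 4 Å MS, O2 (1 atm), CH2Cl2, rt
Reagents that add atoms: none
Why: In this Chan–Lam–Evans oxidative coupling the aryl group passes from boron to a copper alkoxide and C–O reductive elimination from trivalent copper forms the ether with retention at C8 because the C8–O bond is never broken, and O8 should react before O7 because it is the less hindered hydroxyl (O7 is flanked by the C6 silyl ether) and sits next to the sp2 carbon C8a of the electron-poor pyranone.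

Step 12
Reactants: 18 5,6-bis-O-(tert-butyldimethylsilyl) ether of the target
Product: 19 (5S,6R,7S,8S)-5,6,7-trihydroxy-8-{[7-methoxy-4-oxo-2-(2-phenylethyl)-4H-chromen-6-yl]oxy}-2-(2-phenylethyl)-5,6,7,8-tetrahydro-4H-chromen-4-one (target)
Conditions: HF·pyridine, pyridine, THF, 0 °C → rt
Reagents that add atoms: none
Why: Fluoride-driven desilylation under buffered, non-basic conditions frees O5 and O6 without ionising the activated C5–O bond or opening either pyranone, so the four stereocentres are delivered unchanged.

Compound list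
1 | 2-methylchromone (2-methyl-4H-chromen-4-one) | Cc1cc(=O)c2ccccc2o1 | starting material
2 | (7S,8S)-7,8-dihydroxy-2-methyl-7,8-dihydro-4H-chromen-4-one (cis-7,8-dihydrodiol) | O[C@@H]1c2oc(C)cc(=O)c2C=C[C@@H]1O | intermediate
3 | (7S,8S)-7,8-(isopropylidenedioxy)-2-methyl-7,8-dihydro-4H-chromen-4-one (acetonide of 2) | CC1(C)O[C@@H]2c3oc(C)cc(=O)c3C=C[C@@H]2O1 | intermediate
4 | 5,6-epoxide of 3 with the epoxide oxygen on the face opposite the dioxolane (not isolated) | CC1(C)O[C@@H]2c3oc(C)cc(=O)c3[C@H]4O[C@H]4[C@@H]2O1 | intermediate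
5 | (5S,6R,7S,8S)-5,6-dihydroxy-7,8-(isopropylidenedioxy)-2-methyl-5,6,7,8-tetrahydro-4H-chromen-4-one (O5 on the face of O7/O8, O6 on the other face) | CC1(C)O[C@@H]2c3oc(C)cc(=O)c3[C@H](O)[C@@H](O)[C@@H]2O1 | intermediate
6 | 5,6-bis-O-(tert-butyldimethylsilyl) ether of 5 | CC1(C)O[C@@H]2c3oc(C)cc(=O)c3[C@H](O[Si](C)(C)C(C)(C)C)[C@@H](O[Si](C)(C)C(C)(C)C)[C@@H]2O1 | intermediate
7 | benzyl bromide | BrCc1ccccc1 | starting material
8 | 5,6-bis-O-(tert-butyldimethylsilyl)-7,8-O-isopropylidene-2-(2-phenylethyl) tetrahydrochromone (configuration as in 5) | CC1(C)O[C@@H]2c3oc(CCc4ccccc4)cc(=O)c3[C@H](O[Si](C)(C)C(C)(C)C)[C@@H](O[Si](C)(C)C(C)(C)C)[C@@H]2O1 | intermediate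
9 | 5,6-bis-O-(tert-butyldimethylsilyl)-7,8-dihydroxy-2-(2-phenylethyl)-5,6,7,8-tetrahydro-4H-chromen-4-one (configuration as in 5) | O[C@@H]1c2oc(CCc3ccccc3)cc(=O)c2[C@H](O[Si](C)(C)C(C)(C)C)[C@@H](O[Si](C)(C)C(C)(C)C)[C@@H]1O | intermediate
10 | paeonol (1-(2-hydroxy-4-methoxyphenyl)ethanone) | CC(=O)c1ccc(OC)cc1O | starting material
11 | 1-(5-bromo-2-hydroxy-4-methoxyphenyl)ethanone | CC(=O)c1cc(Br)c(OC)cc1O | intermediate
12 | 3-phenylpropanoyl chloride | O=C(Cl)CCc1ccccc1 | starting material
13 | 2-acetyl-4-bromo-5-methoxyphenyl 3-phenylpropanoate | CC(=O)c1cc(Br)c(OC)cc1OC(=O)CCc1ccccc1 | intermediate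
14 | 1-(5-bromo-2-hydroxy-4-methoxyphenyl)-5-phenylpentane-1,3-dione (not isolated) | O=C(CC(=O)CCc1ccccc1)c1cc(Br)c(OC)cc1O | intermediate
15 | 6-bromo-7-methoxy-2-(2-phenylethyl)-4H-chromen-4-one | COc1cc2oc(CCc3ccccc3)cc(=O)c2cc1Br | intermediate
16 | 7-methoxy-2-(2-phenylethyl)-6-(4,4,5,5-tetramethyl-1,3,2-dioxaborolan-2-yl)-4H-chromen-4-one (not isolated) | COc1cc2oc(CCc3ccccc3)cc(=O)c2cc1B1OC(C)(C)C(C)(C)O1 | intermediate
17 | potassium trifluoro[7-methoxy-4-oxo-2-(2-phenylethyl)-4H-chromen-6-yl]borate | COc1cc2oc(CCc3ccccc3)cc(=O)c2cc1[B-](F)(F)F.[K+] | intermediate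
18 | 5,6-bis-O-(tert-butyldimethylsilyl) ether of the target | COc1cc2oc(CCc3ccccc3)cc(=O)c2cc1O[C@@H]1c2oc(CCc3ccccc3)cc(=O)c2[C@H](O[Si](C)(C)C(C)(C)C)[C@@H](O[Si](C)(C)C(C)(C)C)[C@@H]1O | intermediate
19 | (5S,6R,7S,8S)-5,6,7-trihydroxy-8-{[7-methoxy-4-oxo-2-(2-phenylethyl)-4H-chromen-6-yl]oxy}-2-(2-phenylethyl)-5,6,7,8-tetrahydro-4H-chromen-4-one | COc1cc2oc(CCc3ccccc3)cc(=O)c2cc1O[C@@H]1c2oc(CCc3ccccc3)cc(=O)c2[C@H](O)[C@@H](O)[C@@H]1O | target

Total step count: 12. Longest linear sequence: 8 steps (steps 1, 2, 3, 4, 5, 6, 11, 12); the aryl branch (steps 7–10) joins at step 11.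

Steps most likely to fail

Step 1 (Proposed new method). The cells may hydroxylate the C5–C6 edge instead, deliver the opposite facial sense or low enantiopurity, or turn the polar substrate over too slowly. The fallback uses known chemistry only. It takes the carbocycle from commercial (1S,2S)-3-bromocyclohexa-3,5-diene-1,2-diol, the established toluene-dioxygenase product of bromobenzene, whose two carbinol carbons already have the configuration needed at C7 and C8 and whose C–Br carbon becomes C8a. It sets out from 12 and comes back to the route at 8, so that steps 1–5 and compounds 1 and 7 are not needed.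
- Acylation of Meldrum's acid with 12 (pyridine, CH2Cl2, 0 °C) gives the acyl Meldrum's acid F1. Heating it with acetone in toluene expels CO2 and gives the dioxinone F2.
- The bromodiol is converted (2,2-dimethoxypropane, TsOH cat.) into the bromodiene acetonide F3. mCPBA epoxidises the unhalogenated alkene anti to the dioxolane to give the bromo epoxide F4.
- Aqueous acid opens F4 at the allylic carbon with inversion to give the bromo trans-diol F5. This is the same relay as in steps 2 and 3 and a known entry to conduritols of this relative configuration.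
- TBSOTf/2,6-lutidine gives the bis-silyl ether F6. Miyaura borylation (B2pin2, Pd(dppf)Cl2, KOAc) gives the alkenyl pinacol boronate F7, and NaBO3·4H2O in THF/H2O oxidises it to the ketone F8 (C8a carbonyl, C4a methylene).
- Kinetic enolisation toward the methylene (LiN(i-Pr)2, Me3SiCl, THF, −78 °C) gives the trimethylsilyl enol ether F9.
- Heating F9 with F2 in toluene at 110 °C releases acetone and the acylketene, which adds to the enol ether in a hetero-Diels–Alder reaction. Loss of trimethylsilanol on mild acid work-up then gives the pyranone 8.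

Step 11. The aryl group may be delivered to O7 instead of O8, or aryl transfer from the hindered ortho-methoxy aryl boron species may stall while it protodeboronates. The fallback reverses the polarity and relies on double inversion at C8; it sets out from 9 and comes back at 18.
- SOCl2/Et3N converts 9 into the 7,8-cyclic sulfite F10, and RuCl3 (cat.)/NaIO4 in MeCN/H2O oxidises it to the 7,8-cyclic sulfate F11.
- One equivalent of LiBr in THF opens F11 by SN2 attack at C8 to give the 8-epi-bromide 7-hydrogen sulfate F12 (handled as its lithium salt, Br anti to O7). C8 is the carbon activated by the adjacent C8a=C4a–C4=O system and it is not shielded by the C6 silyl ether.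
- The phenol partner, 6-hydroxy-7-methoxy-2-(2-phenylethyl)chromone F13, is made from 17 with KHSO5 (as 2KHSO5·KHSO4·K2SO4) in aqueous acetone.
- The cesium salt of F13 (Cs2CO3, DMF) displaces the bromide with a second inversion, which places the aryloxy group cis to O7 in the aryl ether 7-hydrogen sulfate F14. No β-hydrogen is anti to the bromide, so substitution should beat elimination.
- Hydrolysis of the sulfate monoester (H2SO4 cat., 1 equiv H2O, THF, rt) gives 18.

Step 5. The base may deprotonate the C8 methine, which would be followed by β-elimination of O7 and aromatisation, or the product may be benzylated a second time. The fallback avoids a carbanion on the polyol; it sets out from 6 and comes back at 8.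
- Riley oxidation (SeO2, 1,4-dioxane, 90 °C) of the 2-methyl group, the only allylic CH3, gives the 2-carbaldehyde F15.
- Wittig olefination with benzylidenetriphenylphosphorane (from commercial benzyltriphenylphosphonium chloride and NaN(SiMe3)2, THF, −78 °C) gives the 2-styryl compound F16 as an E/Z mixture.
- Diimide (2-nitrobenzenesulfonyl hydrazide, Et3N) or H2 over RhCl(PPh3)3 reduces the disubstituted alkene and leaves the pyranone double bonds, giving 8.

Further compounds
F1 | step 1 | 5-(1-hydroxy-3-phenylpropylidene)-2,2-dimethyl-1,3-dioxane-4,6-dione | CC1(C)OC(=O)C(=C(O)CCc2ccccc2)C(=O)O1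
F2 | step 1 | 2,2-dimethyl-6-(2-phenylethyl)-4H-1,3-dioxin-4-one | CC1(C)OC(CCc2ccccc2)=CC(=O)O1
F3 | step 1 | acetonide of (1S,2S)-3-bromocyclohexa-3,5-diene-1,2-diol | CC1(C)O[C@@H]2C(Br)=CC=C[C@@H]2O1
F4 | step 1 | bromo epoxide, epoxide oxygen anti to the dioxolane | CC1(C)O[C@@H]2C(Br)=C[C@H]3O[C@H]3[C@@H]2O1
F5 | step 1 | bromo trans-diol (hydroxyl at the allylic carbon cis to the dioxolane) | CC1(C)O[C@@H]2C(Br)=C[C@H](O)[C@@H](O)[C@@H]2O1
F6 | step 1 | bis-O-(tert-butyldimethylsilyl) ether of F5 | CC1(C)O[C@@H]2C(Br)=C[C@H](O[Si](C)(C)C(C)(C)C)[C@@H](O[Si](C)(C)C(C)(C)C)[C@@H]2O1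
F7 | step 1 | alkenyl pinacol boronate from F6 | CC1(C)O[C@@H]2C(B3OC(C)(C)C(C)(C)O3)=C[C@H](O[Si](C)(C)C(C)(C)C)[C@@H](O[Si](C)(C)C(C)(C)C)[C@@H]2O1
F8 | step 1 | 3,4-bis(silyloxy)-5,6-(isopropylidenedioxy)cyclohexanone from F7 | CC1(C)O[C@@H]2C(=O)C[C@H](O[Si](C)(C)C(C)(C)C)[C@@H](O[Si](C)(C)C(C)(C)C)[C@@H]2O1
F9 | step 1 | trimethylsilyl enol ether of F8 | CC1(C)O[C@@H]2C(O[Si](C)(C)C)=C[C@H](O[Si](C)(C)C(C)(C)C)[C@@H](O[Si](C)(C)C(C)(C)C)[C@@H]2O1
F10 | step 11 | 7,8-cyclic sulfite of 9 | O=S1O[C@@H]2c3oc(CCc4ccccc4)cc(=O)c3[C@H](O[Si](C)(C)C(C)(C)C)[C@@H](O[Si](C)(C)C(C)(C)C)[C@@H]2O1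
F11 | step 11 | 7,8-cyclic sulfate of 9 | O=S1(=O)O[C@@H]2c3oc(CCc4ccccc4)cc(=O)c3[C@H](O[Si](C)(C)C(C)(C)C)[C@@H](O[Si](C)(C)C(C)(C)C)[C@@H]2O1
F12 | step 11 | 8-epi-bromide 7-hydrogen sulfate | Br[C@H]1c2oc(CCc3ccccc3)cc(=O)c2[C@H](O[Si](C)(C)C(C)(C)C)[C@@H](O[Si](C)(C)C(C)(C)C)[C@@H]1OS(=O)(=O)O
F13 | step 11 | 6-hydroxy-7-methoxy-2-(2-phenylethyl)-4H-chromen-4-one | COc1cc2oc(CCc3ccccc3)cc(=O)c2cc1O
F14 | step 11 | 7-hydrogen sulfate of 18 | COc1cc2oc(CCc3ccccc3)cc(=O)c2cc1O[C@@H]1c2oc(CCc3ccccc3)cc(=O)c2[C@H](O[Si](C)(C)C(C)(C)C)[C@@H](O[Si](C)(C)C(C)(C)C)[C@@H]1OS(=O)(=O)O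
F15 | step 5 | 2-carbaldehyde from 6 | CC1(C)O[C@@H]2c3oc(C=O)cc(=O)c3[C@H](O[Si](C)(C)C(C)(C)C)[C@@H](O[Si](C)(C)C(C)(C)C)[C@@H]2O1
F16 | step 5 | 2-(2-phenylethenyl) compound from F15 | CC1(C)O[C@@H]2c3oc(C=Cc4ccccc4)cc(=O)c3[C@H](O[Si](C)(C)C(C)(C)C)[C@@H](O[Si](C)(C)C(C)(C)C)[C@@H]2O1
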